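All runs were computed from invented constants.

Dawn is the flask in question, followed up to 3.00 min; spring is its twin, run 5 K cooler.

the same everywhere: electrophile 0.61 M; free base 0.915 M; protonated nucleophile 1.83 M
- dawn: temperature 100 °C; the very flask that is asked about, followed so far
- spring: temperature 95 °C; run made earlier
- flask: temperature 100 °C; time 4.0 min

- dawn (time / min: target / %): 0.833: 49.5; 1.50: 56.1; 2.50: 62.8; 3.00: 64.8
- spring (time / min: target / %): 0.833: 43.9; 1.50: 48.7; 2.50: 54.1; 3.00: 55.9

(standard deviation of a reading: 0.5 percentage points)

- north-east: at 4.0 min raise the temperature by 25 K, then wait 4.0 min
- west: at 4.0 min add free base, 50.0 % of the amount charged, then wait 4.0 min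
- south-west: change nothing and wait 4.0 min more
- east: at 4.0 min take out 90 % of the target then present, then wait 4.0 min

- what is taken out of target is counted as made
- the earlier runs were read with a standard deviation of 0.5 percentage points
- additions bring no volume worth counting

- target, in percent of the electrophile first charged, at 4.0 min
- the remedy with the largest gain of target, or "none" below 2 percentage points (north-east / west / south-west / east / none)
- target present, with what was taken out counted in, in percent of the electrophile first charged, after north-east
- target present, with what was taken out counted in, in percent of the electrophile first charged, after east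

First ask where dawn stands. Read it: half of the charge is target by 0.833 min, yet the last 0.500 min add 2 percentage points. So 4.0 min lies in a slow tail. Continue the last step's shrinkage of the unconverted remainder over the remaining 1.00 min, and my figure for now is 68.5 %.

Next ask what heat buys. Compare times at nearly equal target: spring needs 3.00 min for 55.9 %, dawn 1.50 min for 56.1 %. Define this ratio 2.00 as the clock factor, the minutes the cooler run takes per minute of the hotter at equal target. It is read off two readings and carries their scatter. Assume it repeats for each 5 K step: the rise of 25 K is 5 such steps, so one minute hot counts as 32.0 dawn minutes.

Last ask which remedy to take. North-east reaches 132 min of dawn time, south-west 8.00 min. The clock factor weighs heat against waiting and does not price west or east, so choosing north-east is my judgement.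

The forecast gives 68.7 % for now, north-east as best, 97 % after north-east and 81 % after east. It takes the rise as about 20-fold, so my factor is larger. On east it says: “Removing target helps little if the acid is the inhibitor”.

The flask gives 67.8 %. The best remedy is north-east, reaching 95.6 % with a gain of 28 points, more than west's 18 points. East gives 75.2 %, 5.8 points under the forecast; its gain of 7.4 points matches south-west's 7.4 points.

    electrophile + nucleophile → acid set free + target (k = 0.270 M⁻¹ s⁻¹, Ea = 71.0 kJ mol⁻¹)
    nucleophile + acid set free ⇌ protonated nucleophile, settled at all times (K = 1200 M⁻¹, ΔH = −43.0 kJ mol⁻¹)
    acid set free + free base ⇌ salt of the base, settled at all times (K = 180 M⁻¹, ΔH = 20.0 kJ mol⁻¹)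
    electrophile ⇌ dormant form (K = 3.60, k = 0.0750 s⁻¹, Ea = 94.0 kJ mol⁻¹, ΔH = −66.0 kJ mol⁻¹)
    (constants at 100 °C)

Use the clock on this flask: north-east, reckoned at 132 min of dawn time, ends at 95.6 %, above the 89.2 % the unheated flask shows at 40.0 min. Use it on spring: at 4.0 min spring shows 59.1 %, and the flask shows 59.4 % at 2.00 min, which is spring's time divided by 2.00. At 4.00 min the flask's electrophile goes to target at 0.097 of its forward rate to dormant form, against 1.3 just after the start. The dormant form is the resting state of the unreacted electrophile in this flask: at that time c(electrophile) stands at 6.60 % of the electrophile charged, c(dormant form) at 25.6 %.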